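**Plan**

1. Retrosynthesis cuts, in order: the two aryl O-methyl groups (protection); the C(O)–CH2 bond of each β,γ-unsaturated ketone (right arm by C-acylation of an allylic sulfonyl carbanion, left arm by allyl Grignard addition to an N-methoxy-N-methylamide followed by cross-metathesis); then ring bonds C1–C2 and C4–C5 of the cyclopentane (C1 = quaternary carbon carrying the acyl group, C2 = quaternary carbon carrying the CH2C(O) arm, C3–C5 = CH2).
2. Enabling feature: the 1,5-dicarbonyl array O=C–C1–C2–CH2–C=O across the two quaternary ring carbons. C1/C5 are the α/β carbons of a methacrylic unit, and C2 is the β-carbon of a 3-methyl-2-enoyl unit that carries C3–C4. A C4 radical can therefore add to C5, and the C1 enolate that results can add to C2.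
3. Forward: acrylamide 3 and redox-active ester 14 are joined by an electroreductive decarboxylative Giese addition/intramolecular Michael closure that builds the only carbocycle (step 12). The aryl-bearing chain (sulfone 22) is attached next, then the prenyl ketone, then the sulfone is removed and the hydroquinone unmasked.
4. Stereochemistry: C2 from the (R)-4-benzyloxazolidinone on the (Z)-enoyl acceptor; C1 from the magnesium-bridged closed transition state of the ring closure (methyl groups cis); the E side-chain alkene from anti-SN2′ opening of a vinyl epoxide.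

Key step: step 12

Assumption: the stereocentre at the sulfonyl-bearing carbon of 26, 27 and 28 is carried as a mixture of epimers, since it is removed in step 16.

**Route**

Step 1
Reactants: 1 methacryloyl chloride; 2 N,O-dimethylhydroxylamine hydrochloride
Product: 3 N-methoxy-N-methylmethacrylamide
Conditions: Et3N (2.2 equiv), CH2Cl2, 0 °C to rt
Reagents that add atoms: none
Why: N-acylation of the hydroxylamine by the acid chloride (Schotten–Baumann-type amide formation) should give the acrylamide, which later serves as radical acceptor and as ketone precursor.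

Step 2
Reactants: 4 pent-4-ynoic acid
Product: 5 tert-butyl pent-4-ynoate
Conditions: Cl3CC(=NH)OtBu (2 equiv), BF3·OEt2 (cat.), CH2Cl2/cyclohexane, rt
Reagents that add atoms: tert-butyl 2,2,2-trichloroacetimidate, CC(C)(C)OC(=N)C(Cl)(Cl)Cl
Why: Acid-catalysed O-alkylation of the carboxylic acid by the trichloroacetimidate (tert-butyl ester formation) should mask the acid that is released in step 6 as the radical precursor, without touching the alkyne.

Step 3
Reactants: 5 tert-butyl pent-4-ynoate
Product: 7 6-tert-butoxy-6-oxohex-2-ynoic acid, via magnesium acetylide 6 (not isolated)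
Conditions: iPrMgCl·LiCl (1.05 equiv), THF, 0 °C to rt; then CO2 (gas), −20 °C; cold 1 M HCl work-up
Reagents that add atoms: carbon dioxide, O=C=O
Why: The Grignard base deprotonates the terminal alkyne (the tert-butyl ester is inert at this temperature) and the magnesium acetylide is carboxylated (acetylide carboxylation) to the 2-ynoic acid.

Step 4
Reactants: 7 6-tert-butoxy-6-oxohex-2-ynoic acid; 8 (4R)-4-benzyl-1,3-oxazolidin-2-one
Product: 10 tert-butyl 6-[(4R)-4-benzyl-2-oxo-1,3-oxazolidin-3-yl]-6-oxohex-4-ynoate, via mixed pivalic anhydride 9 (not isolated)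
Conditions: PivCl, Et3N, THF, −20 °C; then 8, LiCl, −20 °C to rt
Reagents that add atoms: none
Why: N-acylation of the oxazolidinone through the mixed pivalic anhydride (mixed-anhydride method) should give the 2-ynoyl imide and installs the auxiliary that later controls the facial course of the ring closure.

Step 5
Reactants: 10 tert-butyl 6-[(4R)-4-benzyl-2-oxo-1,3-oxazolidin-3-yl]-6-oxohex-4-ynoate
Product: 11 tert-butyl (4Z)-6-[(4R)-4-benzyl-2-oxo-1,3-oxazolidin-3-yl]-4-methyl-6-oxohex-4-enoate
Conditions: Me2CuLi (1.2 equiv, from CuI and MeLi), THF, −78 °C; quench MeOH/aq NH4Cl at −78 °C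
Reagents that add atoms: lithium dimethylcuprate, [Li+].C[Cu-]C
Why: Conjugate syn-carbocupration of the 2-ynoyl imide and cold protonation of the alkenylcopper place methyl and hydrogen cis, so the chain and the imide carbonyl are cis (Z), the geometry the key step needs.

Step 6
Reactants: 11 tert-butyl (4Z)-6-[(4R)-4-benzyl-2-oxo-1,3-oxazolidin-3-yl]-4-methyl-6-oxohex-4-enoate
Product: 12 (4Z)-6-[(4R)-4-benzyl-2-oxo-1,3-oxazolidin-3-yl]-4-methyl-6-oxohex-4-enoic acid
Conditions: CF3CO2H, CH2Cl2, 0 °C to rt
Reagents that add atoms: none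
Why: Acidolysis of the tert-butyl ester (loss of 2-methylpropene) should free the carboxylic acid while the imide and the Z alkene survive the short exposure to acid.

Step 7
Reactants: 12 (4Z)-6-[(4R)-4-benzyl-2-oxo-1,3-oxazolidin-3-yl]-4-methyl-6-oxohex-4-enoic acid; 13 N-hydroxyphthalimide
Product: 14 1,3-dioxoisoindolin-2-yl (4Z)-6-[(4R)-4-benzyl-2-oxo-1,3-oxazolidin-3-yl]-4-methyl-6-oxohex-4-enoate
Conditions: N,N'-diisopropylcarbodiimide, DMAP (cat.), CH2Cl2, rt
Reagents that add atoms: none
Why: Carbodiimide-mediated esterification (Steglich esterification) should give the redox-active ester, which is reduced at a mild potential in the key step.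

Step 8
Reactants: 15 4-methoxy-2-methylphenol
Product: 16 2-bromo-4-methoxy-6-methylphenol
Conditions: N-bromosuccinimide, MeCN, 0 °C
Reagents that add atoms: N-bromosuccinimide, O=C1CCC(=O)N1Br
Why: Electrophilic aromatic bromination should go ortho to the free phenol, the only open position activated by OH, since the para position carries OMe and the other ortho position carries methyl.

Step 9
Reactants: 16 2-bromo-4-methoxy-6-methylphenol
Product: 17 1-bromo-2,5-dimethoxy-3-methylbenzene
Conditions: MeI, K2CO3, acetone, reflux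
Reagents that add atoms: iodomethane, CI
Why: Williamson ether synthesis gives the dimethyl ether, which survives the organometallic steps and is removed oxidatively at the end.

Step 10
Reactants: 17 1-bromo-2,5-dimethoxy-3-methylbenzene; 18 2-methyl-2-vinyloxirane (racemic)
Product: 20 (2E)-4-(2,5-dimethoxy-3-methylphenyl)-2-methylbut-2-en-1-ol, via aryl Grignard reagent 19 (not isolated)
Conditions: Mg, THF, 50 °C; then CuI (10 mol%), 18 (1.3 equiv), THF, −30 °C; aq NH4Cl
Reagents that add atoms: none
Why: Copper-catalysed anti-SN2′ opening of the vinyl epoxide by the aryl Grignard reagent (allylic substitution) should give the linear allylic alcohol with the E trisubstituted alkene as the major isomer, and minor Z material is removed by recrystallisation of sulfone 22.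

Step 11
Reactants: 20 (2E)-4-(2,5-dimethoxy-3-methylphenyl)-2-methylbut-2-en-1-ol
Product: 22 2,5-dimethoxy-1-methyl-3-[(2E)-3-methyl-4-(phenylsulfonyl)but-2-en-1-yl]benzene, via allylic bromide 21 (not isolated)
Conditions: PBr3 (0.4 equiv), Et2O, 0 °C; then PhSO2Na (1.5 equiv), DMF, rt
Reagents that add atoms: sodium benzenesulfinate, [Na+].[O-]S(=O)c1ccccc1
Why: Bromination of the primary allylic alcohol and SN2 S-alkylation of the sulfinate by the primary allylic bromide should give the allylic sulfone with retention of the E geometry.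

Step 12
Reactants: 14 1,3-dioxoisoindolin-2-yl (4Z)-6-[(4R)-4-benzyl-2-oxo-1,3-oxazolidin-3-yl]-4-methyl-6-oxohex-4-enoate; 3 N-methoxy-N-methylmethacrylamide
Product: 24 (1R,2R)-2-{2-[(4R)-4-benzyl-2-oxo-1,3-oxazolidin-3-yl]-2-oxoethyl}-N-methoxy-N,1,2-trimethylcyclopentane-1-carboxamide, via open-chain magnesium enolate 23 (not isolated)
Conditions: undivided cell, Mg anode, graphite cathode, 3 (4 equiv), Mg(ClO4)2 (1 equiv), nBu4NPF6 (0.1 M), THF, −20 °C, constant current, 2.2 F/mol; AcOH quench at −78 °C
Reagents that add atoms: none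
Why: Proposed new method: the cathode reduces the N-acyloxyphthalimide of 14 (the most easily reduced group present), which loses phthalimide anion and CO2 to give a primary alkyl radical that adds to the CH2 terminus of 3 (Giese addition, first new bond); the tertiary α-amido radical is then reduced to magnesium enolate 23 (radical–polar crossover), which adds in a 5-exo-trig intramolecular Michael reaction to the β-carbon of the Mg-chelated (Z)-enoyl imide (second new bond, closing the cyclopentane and creating both quaternary centres). The closest known reaction types are the decarboxylative Giese addition of redox-active esters, electroreductive radical–polar crossover carbofunctionalisation of alkenes, and photoredox radical addition–polar cyclisation cascades that end in an intramolecular alkylation; ending the cascade by a Michael addition that forms two vicinal quaternary carbons is the new element. The ring carbon that bears the CH2C(O) arm is controlled by the (R)-4-benzyl group of the auxiliary, which shields one face of the s-cis, Mg-chelated enoyl imide so that the enolate adds anti to benzyl, and with the Z alkene this face gives the required configuration. The carboxamide-bearing ring carbon is controlled by a closed transition state in which the enolate oxygen and the imide carbonyls share the magnesium ion; because the Z geometry puts the imide on the tether side of the alkene, only the enolate can lie over it, which places the carboxamide cis to the CH2C(O) arm and the two methyl groups cis. The step needs intermolecular radical addition to outrun the reversible 3-exo closure of the homoallyl radical, regiospecific formation of the hindered enolate, and ring closure faster than proton transfer, which are served by the excess of 3, by the crossover itself (a base would deprotonate the γ-positions of the enoyl imide instead) and by Lewis-acid activation of the acceptor. A purely radical ring closure is avoided on purpose, since the electrophilic α-amido radical would attack the electron-poor alkene slowly and preferentially in the 6-endo sense.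

Step 13
Reactants: 24 (1R,2R)-2-{2-[(4R)-4-benzyl-2-oxo-1,3-oxazolidin-3-yl]-2-oxoethyl}-N-methoxy-N,1,2-trimethylcyclopentane-1-carboxamide; 22 2,5-dimethoxy-1-methyl-3-[(2E)-3-methyl-4-(phenylsulfonyl)but-2-en-1-yl]benzene
Product: 26 (1R,2R)-2-[(4E)-6-(2,5-dimethoxy-3-methylphenyl)-4-methyl-2-oxo-3-(phenylsulfonyl)hex-4-en-1-yl]-N-methoxy-N,1,2-trimethylcyclopentane-1-carboxamide, via lithiated sulfone 25 (not isolated)
Conditions: 22 (2.1 equiv), nBuLi (2.0 equiv), THF, −78 °C; then 24, −78 to −40 °C; aq NH4Cl (excess 22 recovered)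
Reagents that add atoms: none
Why: The α-lithiated allylic sulfone attacks the exocyclic imide carbonyl through its α-carbon (C-acylation of a sulfonyl carbanion, Claisen-type) to give the β-keto sulfone and release the auxiliary, the second equivalent of carbanion deprotonating the acidic product, while the hindered N-methoxy-N-methylamide does not react at this temperature.

Step 14
Reactants: 26 (1R,2R)-2-[(4E)-6-(2,5-dimethoxy-3-methylphenyl)-4-methyl-2-oxo-3-(phenylsulfonyl)hex-4-en-1-yl]-N-methoxy-N,1,2-trimethylcyclopentane-1-carboxamide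
Product: 27 1-{(1R,2R)-2-[(4E)-6-(2,5-dimethoxy-3-methylphenyl)-4-methyl-2-oxo-3-(phenylsulfonyl)hex-4-en-1-yl]-1,2-dimethylcyclopentyl}but-3-en-1-one
Conditions: allylmagnesium bromide (4 equiv), THF, −78 to 0 °C; aq NH4Cl at 0 °C
Reagents that add atoms: allylmagnesium bromide, C=CC[Mg]Br
Why: One equivalent of the Grignard reagent turns the β-keto sulfone into its unreactive magnesium enolate, and the small, highly reactive allyl nucleophile adds once to the hindered N-methoxy-N-methylamide, whose chelated tetrahedral intermediate collapses to the ketone only on work-up (ketone synthesis from an N-methoxy-N-methylamide).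

Step 15
Reactants: 27 1-{(1R,2R)-2-[(4E)-6-(2,5-dimethoxy-3-methylphenyl)-4-methyl-2-oxo-3-(phenylsulfonyl)hex-4-en-1-yl]-1,2-dimethylcyclopentyl}but-3-en-1-one
Product: 28 1-{(1R,2R)-2-[(4E)-6-(2,5-dimethoxy-3-methylphenyl)-4-methyl-2-oxo-3-(phenylsulfonyl)hex-4-en-1-yl]-1,2-dimethylcyclopentyl}-4-methylpent-3-en-1-one
Conditions: 2-methylbut-2-ene (excess), second-generation Grubbs catalyst RuCl2(=CHPh)(PCy3)(H2IMes) (5 mol%), 1,4-benzoquinone (10 mol%), CH2Cl2, 40 °C
Reagents that add atoms: 2-methylbut-2-ene, CC=C(C)C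
Why: Olefin cross-metathesis of the terminal allyl group with 2-methylbut-2-ene should turn allyl into prenyl, the trisubstituted alkene of the other chain being inert to the catalyst.

Step 16
Reactants: 28 1-{(1R,2R)-2-[(4E)-6-(2,5-dimethoxy-3-methylphenyl)-4-methyl-2-oxo-3-(phenylsulfonyl)hex-4-en-1-yl]-1,2-dimethylcyclopentyl}-4-methylpent-3-en-1-one
Product: 29 1-{(1R,2R)-2-[(4E)-6-(2,5-dimethoxy-3-methylphenyl)-4-methyl-2-oxohex-4-en-1-yl]-1,2-dimethylcyclopentyl}-4-methylpent-3-en-1-one
Conditions: SmI2 (3 equiv), THF/MeOH, −78 °C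
Reagents that add atoms: none
Why: Single-electron reductive desulfonylation of the β-keto sulfone gives a samarium dienolate that methanol protonates at the α-carbon, which should deliver the β,γ-unsaturated ketone with the E alkene intact, and the hindered isolated ketone is not reduced at −78 °C.

Step 17
Reactants: 29 1-{(1R,2R)-2-[(4E)-6-(2,5-dimethoxy-3-methylphenyl)-4-methyl-2-oxohex-4-en-1-yl]-1,2-dimethylcyclopentyl}-4-methylpent-3-en-1-one
Product: 31 CNP0294415.1 (the target hydroquinone), via quinone 30 (not isolated)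
Conditions: (NH4)2Ce(NO3)6 (2.5 equiv), MeCN/H2O, 0 °C; then aq Na2S2O4, EtOAc, rt, under argon
Reagents that add atoms: water, O
Why: Oxidative demethylation of the 1,4-dimethoxyarene to the 1,4-benzoquinone and dithionite reduction (quinone to hydroquinone) under near-neutral conditions should unmask the hydroquinone without isomerising the two β,γ-unsaturated ketones.

**Compound list**

1 | methacryloyl chloride | CC(=C)C(Cl)=O | starting material
2 | N,O-dimethylhydroxylamine hydrochloride | CNOC.Cl | starting material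
3 | N-methoxy-N-methylmethacrylamide | CON(C)C(=O)C(C)=C | intermediate
4 | pent-4-ynoic acid | C#CCCC(=O)O | starting material
5 | tert-butyl pent-4-ynoate | C#CCCC(=O)OC(C)(C)C | intermediate
6 | chloromagnesium acetylide of 5 | CC(C)(C)OC(=O)CCC#C[Mg]Cl | intermediate (not isolated)
7 | 6-tert-butoxy-6-oxohex-2-ynoic acid | OC(=O)C#CCCC(=O)OC(C)(C)C | intermediate
8 | (4R)-4-benzyl-1,3-oxazolidin-2-one | O=C1N[C@H](Cc2ccccc2)CO1 | starting material
9 | mixed pivalic anhydride of 7 | CC(C)(C)OC(=O)CCC#CC(=O)OC(=O)C(C)(C)C | intermediate (not isolated)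
10 | tert-butyl 6-[(4R)-4-benzyl-2-oxo-1,3-oxazolidin-3-yl]-6-oxohex-4-ynoate | CC(C)(C)OC(=O)CCC#CC(=O)N1[C@H](Cc2ccccc2)COC1=O | intermediate
11 | tert-butyl (4Z)-6-[(4R)-4-benzyl-2-oxo-1,3-oxazolidin-3-yl]-4-methyl-6-oxohex-4-enoate | CC(C)(C)OC(=O)CC/C(C)=C\C(=O)N1[C@H](Cc2ccccc2)COC1=O | intermediate
12 | (4Z)-6-[(4R)-4-benzyl-2-oxo-1,3-oxazolidin-3-yl]-4-methyl-6-oxohex-4-enoic acid | OC(=O)CC/C(C)=C\C(=O)N1[C@H](Cc2ccccc2)COC1=O | intermediate
13 | N-hydroxyphthalimide | ON1C(=O)c2ccccc2C1=O | starting material
14 | 1,3-dioxoisoindolin-2-yl (4Z)-6-[(4R)-4-benzyl-2-oxo-1,3-oxazolidin-3-yl]-4-methyl-6-oxohex-4-enoate | O=C(ON1C(=O)c2ccccc2C1=O)CC/C(C)=C\C(=O)N3[C@H](Cc4ccccc4)COC3=O | intermediate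
15 | 4-methoxy-2-methylphenol | COc1ccc(O)c(C)c1 | starting material
16 | 2-bromo-4-methoxy-6-methylphenol | COc1cc(C)c(O)c(Br)c1 | intermediate
17 | 1-bromo-2,5-dimethoxy-3-methylbenzene | COc1cc(C)c(OC)c(Br)c1 | intermediate
18 | 2-methyl-2-vinyloxirane (racemic) | C=CC1(C)CO1 | starting material
19 | (2,5-dimethoxy-3-methylphenyl)magnesium bromide | COc1cc(C)c(OC)c([Mg]Br)c1 | intermediate (not isolated)
20 | (2E)-4-(2,5-dimethoxy-3-methylphenyl)-2-methylbut-2-en-1-ol | OC/C(C)=C/Cc1cc(OC)cc(C)c1OC | intermediate
21 | 1-[(2E)-4-bromo-3-methylbut-2-en-1-yl]-2,5-dimethoxy-3-methylbenzene | BrC/C(C)=C/Cc1cc(OC)cc(C)c1OC | intermediate (not isolated)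
22 | 2,5-dimethoxy-1-methyl-3-[(2E)-3-methyl-4-(phenylsulfonyl)but-2-en-1-yl]benzene | O=S(=O)(C/C(C)=C/Cc1cc(OC)cc(C)c1OC)c2ccccc2 | intermediate
23 | open-chain enolate of the Giese adduct (magnesium salt) | CON(C)C([O-])=C(C)CCC/C(C)=C\C(=O)N1[C@H](Cc2ccccc2)COC1=O | intermediate (not isolated)
24 | (1R,2R)-2-{2-[(4R)-4-benzyl-2-oxo-1,3-oxazolidin-3-yl]-2-oxoethyl}-N-methoxy-N,1,2-trimethylcyclopentane-1-carboxamide (methyl groups cis) | CON(C)C(=O)[C@]1(C)CCC[C@]1(C)CC(=O)N2[C@H](Cc3ccccc3)COC2=O | intermediate
25 | α-lithio derivative of sulfone 22 | [Li]C(S(=O)(=O)c1ccccc1)/C(C)=C/Cc2cc(OC)cc(C)c2OC | intermediate (not isolated)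
26 | (1R,2R)-2-[(4E)-6-(2,5-dimethoxy-3-methylphenyl)-4-methyl-2-oxo-3-(phenylsulfonyl)hex-4-en-1-yl]-N-methoxy-N,1,2-trimethylcyclopentane-1-carboxamide (epimers at the sulfonyl carbon) | CON(C)C(=O)[C@]1(C)CCC[C@]1(C)CC(=O)C(S(=O)(=O)c2ccccc2)/C(C)=C/Cc3cc(OC)cc(C)c3OC | intermediate
27 | 1-{(1R,2R)-2-[(4E)-6-(2,5-dimethoxy-3-methylphenyl)-4-methyl-2-oxo-3-(phenylsulfonyl)hex-4-en-1-yl]-1,2-dimethylcyclopentyl}but-3-en-1-one | C=CCC(=O)[C@]1(C)CCC[C@]1(C)CC(=O)C(S(=O)(=O)c2ccccc2)/C(C)=C/Cc3cc(OC)cc(C)c3OC | intermediate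
28 | 1-{(1R,2R)-2-[(4E)-6-(2,5-dimethoxy-3-methylphenyl)-4-methyl-2-oxo-3-(phenylsulfonyl)hex-4-en-1-yl]-1,2-dimethylcyclopentyl}-4-methylpent-3-en-1-one | CC(C)=CCC(=O)[C@]1(C)CCC[C@]1(C)CC(=O)C(S(=O)(=O)c2ccccc2)/C(C)=C/Cc3cc(OC)cc(C)c3OC | intermediate
29 | 1-{(1R,2R)-2-[(4E)-6-(2,5-dimethoxy-3-methylphenyl)-4-methyl-2-oxohex-4-en-1-yl]-1,2-dimethylcyclopentyl}-4-methylpent-3-en-1-one | CC(C)=CCC(=O)[C@]1(C)CCC[C@]1(C)CC(=O)C/C(C)=C/Cc2cc(OC)cc(C)c2OC | intermediate
30 | 2-methyl-6-substituted 1,4-benzoquinone corresponding to 31 | CC(C)=CCC(=O)[C@]1(C)CCC[C@]1(C)CC(=O)C/C(C)=C/CC2=CC(=O)C=C(C)C2=O | intermediate (not isolated)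
31 | CNP0294415.1: (1R,2R)-cyclopentane with cis methyl groups, 4-methylpent-3-enoyl group on C1, (4E)-6-(2,5-dihydroxy-3-methylphenyl)-4-methyl-2-oxohex-4-en-1-yl group on C2 | CC(C)=CCC(=O)[C@]1(C)CCC[C@]1(C)CC(=O)C/C(C)=C/Cc1cc(O)cc(C)c1O | target

**Totals**

Total step count: 17. Longest linear sequence: 12 steps (steps 2–7, then 12–17).

**Steps most likely to fail**

Step 12 (Proposed new method). The tertiary enolate may be quenched by proton transfer from the γ-C–H bonds of the enoyl imide, or may add to a second molecule of 3, before it closes the ring. The homoallyl radical may close to a cyclopropylcarbinyl radical that is reduced. Facial control in the Michael closure may be poor, and the magnesium-bound acceptor may be reduced at the cathode. The fallback uses the known thiyl-radical-catalysed [3+2] annulation of a vinylcyclopropane with an electron-poor alkene; it sets out from 3 and comes back at 24. 1-Methyl-1-vinylcyclopropane F1 (Wittig methylenation of 1-methylcyclopropanecarbaldehyde) and 3 are heated with PhSSPh (cat.) and AIBN in benzene at 80 °C. Ring opening of the thiyl adduct gives the homoallyl radical, which adds to 3; 5-exo closure and loss of the thiyl radical form the same two ring bonds and should give N-methoxy-N,1,2-trimethyl-2-vinylcyclopentane-1-carboxamide F2 as a mixture of racemic diastereomers. Anti-Markovnikov hydroboration–oxidation (9-BBN, then NaBO3) should give 2-(2-hydroxyethyl)-N-methoxy-N,1,2-trimethylcyclopentane-1-carboxamide F3. Oxidation (TEMPO, PhI(OAc)2, MeCN/H2O) should give 2-{2-[methoxy(methyl)carbamoyl]-1,2-dimethylcyclopentyl}acetic acid F4. N-Acylation of 8 with F4 (PivCl, Et3N, LiCl) gives diastereomeric imides, from which 24 is separated by chromatography and crystallisation; here the auxiliary serves as resolving group.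

Step 13. The basic sulfonyl carbanion may enolise the imide instead of adding to it, or may attack the ring carbonyl of the oxazolidinone so that the auxiliary is opened and not displaced. The fallback moves the C–C bond formation to the aldehyde oxidation level; it sets out from 24 and comes back at 26. Reductive removal of the auxiliary (LiBH4, THF/MeOH, 0 °C) should give (1R,2R)-2-(2-hydroxyethyl)-N-methoxy-N,1,2-trimethylcyclopentane-1-carboxamide F5. Dess–Martin oxidation should give (1R,2R)-N-methoxy-N,1,2-trimethyl-2-(2-oxoethyl)cyclopentane-1-carboxamide F6. Addition of lithiated sulfone 25 (1.1 equiv, THF, −78 °C) should give the β-hydroxy sulfone (1R,2R)-2-[(4E)-6-(2,5-dimethoxy-3-methylphenyl)-2-hydroxy-4-methyl-3-(phenylsulfonyl)hex-4-en-1-yl]-N-methoxy-N,1,2-trimethylcyclopentane-1-carboxamide F7. A second Dess–Martin oxidation gives 26.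

Step 14. The Grignard reagent may fail to add to a carboxamide flanked by two quaternary carbons, or may act as a base on the N-methoxy group with loss of the N–O unit. The fallback adds the nucleophile at the less hindered aldehyde level and re-oxidises; it sets out from 26 and comes back at 28. The β-keto sulfone is protected as its sodium enolate (NaH, THF) and the N-methoxy-N-methylamide is reduced with iBu2AlH at −78 °C (AcOH quench), which should give the aldehyde (1R,2R)-2-[(4E)-6-(2,5-dimethoxy-3-methylphenyl)-4-methyl-2-oxo-3-(phenylsulfonyl)hex-4-en-1-yl]-1,2-dimethylcyclopentane-1-carbaldehyde F8. Aldehyde-selective allylboration with allylboronic acid pinacol ester should give the homoallylic alcohol 1-{(1R,2R)-2-(1-hydroxybut-3-en-1-yl)-1,2-dimethylcyclopentyl}-6-(2,5-dimethoxy-3-methylphenyl)-4-methyl-3-(phenylsulfonyl)hex-4-en-2-one F9. Cross-metathesis with 2-methylbut-2-ene (second-generation Grubbs catalyst RuCl2(=CHPh)(PCy3)(H2IMes)) should give the prenyl carbinol 1-{(1R,2R)-2-(1-hydroxy-4-methylpent-3-en-1-yl)-1,2-dimethylcyclopentyl}-6-(2,5-dimethoxy-3-methylphenyl)-4-methyl-3-(phenylsulfonyl)hex-4-en-2-one F10. Dess–Martin oxidation gives 28.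

**Further compounds**

F1 | step 12 | 1-methyl-1-vinylcyclopropane | C=CC1(C)CC1
F2 | step 12 | N-methoxy-N,1,2-trimethyl-2-vinylcyclopentane-1-carboxamide (mixture of stereoisomers) | CON(C)C(=O)C1(C)CCCC1(C)C=C
F3 | step 12 | 2-(2-hydroxyethyl)-N-methoxy-N,1,2-trimethylcyclopentane-1-carboxamide (mixture of stereoisomers) | CON(C)C(=O)C1(C)CCCC1(C)CCO
F4 | step 12 | 2-{2-[methoxy(methyl)carbamoyl]-1,2-dimethylcyclopentyl}acetic acid (mixture of stereoisomers) | CON(C)C(=O)C1(C)CCCC1(C)CC(O)=O
F5 | step 13 | (1R,2R)-2-(2-hydroxyethyl)-N-methoxy-N,1,2-trimethylcyclopentane-1-carboxamide | CON(C)C(=O)[C@]1(C)CCC[C@]1(C)CCO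
F6 | step 13 | (1R,2R)-N-methoxy-N,1,2-trimethyl-2-(2-oxoethyl)cyclopentane-1-carboxamide | CON(C)C(=O)[C@]1(C)CCC[C@]1(C)CC=O
F7 | step 13 | (1R,2R)-2-[(4E)-6-(2,5-dimethoxy-3-methylphenyl)-2-hydroxy-4-methyl-3-(phenylsulfonyl)hex-4-en-1-yl]-N-methoxy-N,1,2-trimethylcyclopentane-1-carboxamide | CON(C)C(=O)[C@]1(C)CCC[C@]1(C)CC(O)C(S(=O)(=O)c2ccccc2)/C(C)=C/Cc3cc(OC)cc(C)c3OC
F8 | step 14 | (1R,2R)-2-[(4E)-6-(2,5-dimethoxy-3-methylphenyl)-4-methyl-2-oxo-3-(phenylsulfonyl)hex-4-en-1-yl]-1,2-dimethylcyclopentane-1-carbaldehyde | O=C[C@]1(C)CCC[C@]1(C)CC(=O)C(S(=O)(=O)c2ccccc2)/C(C)=C/Cc3cc(OC)cc(C)c3OC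
F9 | step 14 | 1-{(1R,2R)-2-(1-hydroxybut-3-en-1-yl)-1,2-dimethylcyclopentyl}-6-(2,5-dimethoxy-3-methylphenyl)-4-methyl-3-(phenylsulfonyl)hex-4-en-2-one | C=CCC(O)[C@]1(C)CCC[C@]1(C)CC(=O)C(S(=O)(=O)c2ccccc2)/C(C)=C/Cc3cc(OC)cc(C)c3OC
F10 | step 14 | 1-{(1R,2R)-2-(1-hydroxy-4-methylpent-3-en-1-yl)-1,2-dimethylcyclopentyl}-6-(2,5-dimethoxy-3-methylphenyl)-4-methyl-3-(phenylsulfonyl)hex-4-en-2-one | CC(C)=CCC(O)[C@]1(C)CCC[C@]1(C)CC(=O)C(S(=O)(=O)c2ccccc2)/C(C)=C/Cc3cc(OC)cc(C)c3OC
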